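The vessel is closed and stirred, and the gas held above it feeds in the free base that takes up the acid set free.

    electrophile + nucleophile → acid set free + target (k1 = 155 M⁻¹ s⁻¹)
    acid set free + free base ⇌ salt of the base, settled at all times (K2 = 3.0 × 10⁷ M⁻¹)
    gas ⇌ free base, rate k3*(csat - [free base]) (k3 = 2.06 s⁻¹, csat = 0.042 mM)
    nucleophile + acid set free ⇌ protonated nucleophile, settled at all times (K4 = 20000 M⁻¹)

electrophile 5.0 × 10⁻⁴ M; gas 0.042 mM (held); time 20 s

1. the concentration of nucleophile at which the part of the electrophile that has reacted at 20 s is just 70%, in mM

I carry one quantity, the exposure, which is the rate constant of the main step times the time allowed: 3100 M⁻¹. With the main step alone, the second-order law applies. A nucleophile charge equal to the electrophile charge gives a conversion of 60.8%, which falls short. For unequal charges the integrated law gives 70.3% at 0.625 mM, slightly too much. Interpolating between these two charges puts c nucleophile at 0.621 mM.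

Next I add the gas and the free base. At the start acid forms at 0.0481 mM s⁻¹, and with no free base dissolved the crossing runs at 0.0865 mM s⁻¹, faster than that acid formation, so the acid can pass into the salt and my number stands. Near the end, acid forms at 0.00630 mM s⁻¹, which holds c free base at about 0.0389 mM. The salt balance then leaves c acid at about 3.00 × 10⁻⁷ M.

Last I add the protonation of the nucleophile. At that acid level, hardly any of the nucleophile is protonated, 0.599% by my reckoning, so I stay with 0.621 mM.

The forecast gives 0.622 mM against my 0.621 mM, and says the problem “reduces to plain second-order kinetics”. The simulation gives 0.622 mM.

In this flask, half of the gas crossing up to 20 s is done by 4.91 s, earlier than the 5.32 s by which half of the main step's turnover is done, and 86.6% of the charged nucleophile is still free at 2.00 s. With this charge, the exposure reckoned for 5.00 s gives 33.6% against 33.5% used, and in the late flask, run twice as long, doubled exposure gives 85.2% against the 85.1% that reacted.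

The numbers were drawn at random within sensible limits.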